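(All runs were computed with made-up constants, noise included.)

Each Q spent stays on an adduct in the steps thought possible: J carries 1, E and D 2, L 3, Z 4. Both steps that make or use L have [Q] in their rate, so follow [Q].

| flask | X | Q | remark | time |
|---|---|---|---|---|
| amber | 0.14 M | 0.11 M | run made earlier |  |
| ochre | 0.14 M | 0.26 M | run made earlier |  |
| grey | 0.14 M | 0.50 M | run made earlier |  |
| north-east | 0.14 M | 0.140 M |  | 80 min |
| south | 0.14 M | 0.280 M |  | 80 min |
| south-west | 0.14 M | 0.560 M |  | 80 min |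

| run | time / min | L / % | E / % | X / % |
|---|---|---|---|---|
| amber | 15.0 | 1.3 | 7.1 | 32.5 |
| amber | 30.0 | 1.4 | 9.4 | 26.9 |
| amber | 50.0 | 2.2 | 9.5 | 26.1 |
| amber | 60.0 | 2.8 | 6.4 | 24.2 |
| amber | 80.0 | 5.6 | 7.3 | 23.9 |
| ochre | 8.00 | 2.1 | 13.7 | 30.9 |
| ochre | 20.0 | 6.4 | 20.2 | 17.7 |
| ochre | 40.0 | 10.7 | 14.6 | 13.2 |
| ochre | 60.0 | 10.6 | 10.3 | 12.7 |
| ochre | 80.0 | 10.9 | 7.7 | 12.5 |
| grey | 15.0 | 14.8 | 25.3 | 9.7 |
| grey | 30.0 | 17.9 | 14.6 | 7.2 |
| grey | 50.0 | 12.7 | 8.1 | 6.0 |
| grey | 60.0 | 11.7 | 7.2 | 3.2 |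
| grey | 80.0 | 7.3 | 5.0 | 0.9 |

(standard deviation of a reading: 1 percentage point)

- steps thought possible: E -> D; Q + E -> L; Q + L -> Z; Q + J -> E; X + Q -> J; X <-> G

1. final L, as a percentage of the X charged, for each flask in turn (north-east, south, south-west)

1. Compute the budget. South has 2.00 as its Q budget, the charged [Q] divided by the charged [X], in equivalents of Q per X. North-east has 1.00 and south-west 4.00; amber had 0.786, ochre 1.86, grey 3.57.
2. Solve the lean extreme. Let Q be the limiting reagent: [Q] falls towards nil, and L freezes where it stands. Ochre's readings have that shape, with L reading 10.7% at 40.0 min and 10.9% at 80.0 min.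
3. Solve the rich extreme. Hold [Q] at its charge: each step with Q is pseudo-first-order, and L rises, then decays. Grey's readings have that shape, with L reading 17.9% at 30.0 min and 7.3% at 80.0 min.
4. Place the flasks between the extremes by budget. My own reckoning takes the run with the nearest budget: about 5.6% for north-east, about 10.9% for south, and somewhat under 7.3% for south-west, whose budget is larger than grey's.
5. Set the forecast beside it: 6.5%, 11%, 5%, on the ground that “L at 80 min against Q is a hump”. Its north-east value stands higher than my reading.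
6. The flasks give 4.92%, 11.1%, 6.43%, and the forecast stands within its margin.

    E → D (k = 5.15 × 10⁻⁴ s⁻¹)
    Q + E → L (k = 0.00371 L mol⁻¹ s⁻¹)
    Q + L → Z (k = 0.00399 L mol⁻¹ s⁻¹)
    Q + J → E (k = 0.0135 L mol⁻¹ s⁻¹)
    X + Q → J (k = 0.00591 L mol⁻¹ s⁻¹)
    X ⇌ G (K = 1.50, k = 0.00175 s⁻¹)

In south, the half-life of L by the making of Z alone, the other concentrations as charged, is 10 min, short against 80 min. South's budget of 2.00, with 12% of its Q left at 80.0 min, means 1.76 equivalents spent per X, and its adducts carry 1.75. South-west's budget of 4.00, with 26% left, means 2.96 spent, and its adducts carry 2.96.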